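**Plan**
1. The last cut is the spiro-dihydropyran (O–C11 and C13–CH2), opened by a retro-hetero-Diels–Alder reaction into (+)-alantolactone 22 and ent-β-elemenal 35; in 22 the C11=C13 methylene, the cis-lactone (C7–C11, C8–O) and C15 are then cut back to ene-dione 14.
2. Rings A and B are cut at C5–C10 and C8–C9: in ring B the oxygen-bearing C8 and the alkene carbon C5 end the four-carbon unit C5–C6–C7–C8, which is the retron of a 7-oxabicyclo[2.2.1]heptene with its C5–O bond cleaved, that is, of a furan (C5–C8 plus O8) added to the alkene C9=C10.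
3. Forward: keto acid 1 → furan enone 6 (4 steps); the intramolecular furan Diels–Alder reaction closes rings A and B; then the helpers leave: the C1 ketone (activator), the C4 silyloxy group (relay, then ketone trigger for cleaving C5–O, then methylene, then methyl), while the oxygen bridge stays as O8.
4. Stereochemistry: the C4 carbinol (asymmetric transfer hydrogenation) sets C10 in the cycloaddition; the C10 methyl group then directs C8 (hydride), C7 (lactone-driven equilibration) and C4 (hydrogenation); the spiro centre C11 comes from convex-face cycloaddition.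
5. The elemane half is built from (S)-carvone: C10′ by an auxiliary-controlled Michael addition, C5′ by equilibration of an acetyl group.

Key step: step 5

Remark: eudesmane numbering is used for the decalin half (C1–C10, lactone C11–C13, C14 on C10, C15 on C4; β is the face of the C10 methyl group, primed numbers for the elemane half).
Remark: the elemane half of the target has the R configuration at its quaternary carbon, the mirror-image series of commercial (−)-β-elemene, so it is made from (S)-(+)-carvone and not from the natural hydrocarbon.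

**Eudesmanolide half**

Step 1
Reactants: 1 4-(furan-2-yl)-4-oxobutanoic acid
Product: 3 (R)-5-(furan-2-yl)oxolan-2-one, via (R)-hydroxy acid 2 (not isolated)
Conditions: RuCl[(R,R)-TsDPEN](p-cymene) (1 mol%), HCO2H/Et3N 5:2, 40 °C; then PPTS (cat.), PhMe, 60 °C
Reagents that add atoms: none
Why: Noyori asymmetric transfer hydrogenation of the 2-furyl ketone (aryl/alkyl discrimination as for acetophenone, the (R,R)-ligand giving the (R)-carbinol) followed by γ-lactonisation should set the C4 carbinol centre that later relays chirality.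

Step 2
Reactants: 3 (R)-5-(furan-2-yl)oxolan-2-one
Product: 4 (R)-4-(furan-2-yl)-4-hydroxy-N-methoxy-N-methylbutanamide
Conditions: MeNH(OMe)·HCl, i-PrMgCl, THF, −20 °C
Reagents that add atoms: N,O-dimethylhydroxylamine hydrochloride, CNOC.Cl
Why: Weinreb aminolysis of the lactone by the chloromagnesium amide should open the ring without touching the carbinol centre.

Step 3
Reactants: 4 (R)-hydroxy Weinreb amide
Product: 5 (R)-4-[(tert-butyldimethylsilyl)oxy]-4-(furan-2-yl)-N-methoxy-N-methylbutanamide
Conditions: TBSCl, imidazole, DMF, 23 °C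
Reagents that add atoms: tert-butyldimethylsilyl chloride, CC(C)(C)[Si](C)(C)Cl
Why: Standard silylation of a secondary alcohol gives a bulky, poorly Lewis-basic ether that serves as the equatorial anchor in the key step.

Step 4
Reactants: 5 silylated Weinreb amide
Product: 6 (R)-6-[(tert-butyldimethylsilyl)oxy]-6-(furan-2-yl)-2-methylhex-1-en-3-one
Conditions: CH2=C(Me)MgBr, THF, 0 °C
Reagents that add atoms: isopropenylmagnesium bromide, CC(=C)[Mg]Br
Why: Weinreb ketone synthesis stops at the ketone through the chelated tetrahedral intermediate and delivers the 2-methyl enone dienophile (C9, C10, C14).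

Step 5
Reactants: 6 furan enone
Product: 7 cycloadduct, 4α-[(tert-butyldimethylsilyl)oxy]-5α,8α-epoxy-10β-methyl-decal-6-en-1-one (11-oxatricyclo[6.2.1.0(1,6)]undec-9-en-5-one skeleton; oxygen bridge anti to the C10 methyl, silyloxy group syn to the bridge)
Conditions: MeAlCl2 (1.1 equiv), CH2Cl2, −78 °C
Reagents that add atoms: none
Why: Complexation of the enone carbonyl by MeAlCl2 lowers the LUMO of C9=C10, and the furan (C5=C6–C7=C8) adds to it in a concerted, asynchronous [4+2] cycloaddition that forms C5–C10 and C8–C9 together (intramolecular Diels–Alder reaction of a furan). The closest known reaction type is the MeAlCl2-promoted cyclisation of 2-(5-oxohex-5-enyl)furans to 11-oxatricyclo[6.2.1.0(1,6)]undec-9-en-5-ones, which the substrate matches apart from the silyloxy group. Ring A closes by bonding of the tether-bearing furan carbon C5 to the internal alkene carbon C10, the only mode the four-atom tether allows, and ring B closes as the carbocyclic six-membered ring of the 7-oxabicyclo[2.2.1]heptene when C8 bonds to the terminal carbon C9. C5 and C8 are set cis by the suprafacial addition, C10 is set by the tether, which can only lie exo (C1 syn to the oxygen bridge, methyl endo and anti to it), and the absolute sense of all three follows from C4, whose silyloxy group should take the equatorial site of the chair-like tether because the axial site is syn-diaxial to the endo methyl group. The step needs facial diastereoselectivity and a favourable position of a reversible equilibrium; the first is secured by the C4 substituent, the second by the low temperature and the stoichiometric Lewis acid, which binds the adduct ketone.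

Step 6
Reactants: 7 cycloadduct ketone
Product: 9 1-deoxo cycloadduct, 4α-[(tert-butyldimethylsilyl)oxy]-5α,8α-epoxy-10β-methyl-decal-6-ene, via N-silyl hydrazone 8 (not isolated)
Conditions: TBSNHNHTBS, Sc(OTf)3 (cat.), CHCl3, 23 °C; then KOt-Bu, t-BuOH, DMSO, 23→60 °C
Reagents that add atoms: none
Why: Wolff–Kishner reduction in its low-temperature N-silyl hydrazone variant should remove the activating C1 carbonyl below the temperature of cycloreversion, and the quaternary C10 cannot epimerise.

Step 7
Reactants: 9 1-deoxo cycloadduct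
Product: 10 4α-hydroxy-5α,8α-epoxy-10β-methyl-decal-6-ene
Conditions: Bu4NF, THF, 23 °C
Reagents that add atoms: none
Why: Fluoride desilylation frees the relay carbinol under conditions that leave the strained allylic ether bridge intact.

Step 8
Reactants: 10 bridged alcohol
Product: 11 5α,8α-epoxy-10β-methyl-decal-6-en-4-one
Conditions: Dess–Martin periodinane, CH2Cl2, 23 °C
Reagents that add atoms: none
Why: Dess–Martin oxidation erases the C4 centre once it has done its work and makes the bridge oxygen an α-alkoxy substituent of a ketone.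

Step 9
Reactants: 11 bridged α-alkoxy ketone
Product: 13 8α-hydroxy-10β-methyl-Δ5(6)-octal-4-one, via deconjugated ketone 12 (not isolated)
Conditions: SmI2 (2.2 equiv), THF/MeOH, −78 °C; then DBU (cat.), CH2Cl2, 23 °C
Reagents that add atoms: none
Why: Samarium diiodide reduction of an α-alkoxy ketone (ketyl formation, expulsion of the bridging alkoxide from C5, as in the opening of oxabicyclic ketones) cleaves only the C5–O bond, and base then moves the alkene into conjugation as C5=C6, leaving O8 as the free 8α-alcohol.

Step 10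
Reactants: 13 hydroxy enone
Product: 14 10β-methyl-Δ5(6)-octalin-4,8-dione
Conditions: Dess–Martin periodinane, CH2Cl2, 23 °C
Reagents that add atoms: none
Why: Dess–Martin oxidation removes the C8 configuration that the cycloaddition had to set anti to the C10 methyl group and makes C7 a doubly activated (vinylogous β-diketone) position.

Step 11
Reactants: 14 ene-dione
Product: 15 methyl 2-(10β-methyl-4,8-dioxo-Δ5(6)-octalin-7-yl)acetate (C7 epimers)
Conditions: LiN(SiMe3)2 (1.0 equiv), THF, −78 °C; BrCH2CO2Me
Reagents that add atoms: methyl bromoacetate, COC(=O)CBr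
Why: Enolate alkylation of the delocalised O4–C8 enolate should occur at C7 because the other carbon terminus, C5, is shielded by the adjacent quaternary C10, and both C7 epimers are usable since the centre is set in step 12.

Step 12
Reactants: 15 alkylated ene-dione
Product: 17 cis-fused keto lactone, 4-oxo-13,15-dinor-eudesm-5-en-12,8β-olide (7α-H, 8α-H), via hydroxy ester 16 (not isolated)
Conditions: NaBH4, MeOH/CH2Cl2, −78 °C; then NaOMe (cat.), MeOH, 23 °C
Reagents that add atoms: none
Why: Chemoselective borohydride reduction of the isolated C8 ketone beside the enone should deliver hydride to the α face anti to the axial C10 methyl group (8β-alcohol), and methoxide then equilibrates C7 through the vinylogous enolate of the enone so that the 7β epimer, the only one able to lactonise onto the 8β-hydroxyl, drains the mixture into the cis-fused lactone.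

Step 13
Reactants: 17 keto lactone
Product: 18 diene lactone, 13-nor-eudesma-4(15),5-dien-12,8β-olide
Conditions: Zn, CH2Br2, TiCl4, THF/CH2Cl2, 0→23 °C
Reagents that add atoms: dibromomethane, BrCBr
Why: Takai–Lombardo methylenation is non-basic and ketone-selective, so the hindered, enolisable enone carbonyl should be converted while the lactone stays untouched.

Step 14
Reactants: 18 diene lactone
Product: 19 13-nor-11,13-dihydroalantolactone (4β-methyl, 4α-H)
Conditions: H2 (1 atm), RhCl(PPh3)3 (cat.), PhH, 23 °C
Reagents that add atoms: none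
Why: Homogeneous hydrogenation with the chlororhodium tris(phosphine) catalyst reduces the 1,1-disubstituted C4=C15 bond and not the trisubstituted C5=C6 bond, and hydrogen should arrive on the α face anti to the axial C10 methyl group, which places C15 β.

Step 15
Reactants: 19 saturated lactone
Product: 22 (+)-alantolactone, via Mannich base 20 (not isolated), via methiodide 21 (not isolated)
Conditions: LiN(i-Pr)2, THF, −78 °C; CH2=NMe2+ I−, −78→23 °C; MeI, MeOH; NaHCO3, 23 °C
Reagents that add atoms: N,N-dimethylmethyleneiminium iodide, C=[N+](C)C.[I-]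
Why: Mannich aminomethylation of the lactone enolate followed by quaternisation and Hofmann-type elimination is the standard α-methylenation of γ-lactones, and C11 is the only enolisable position.

**Elemane half**

Step 16
Reactants: 23 (S)-(+)-carvone
Product: 24 (5S)-2-methyl-5-(prop-1-en-2-yl)cyclohexan-1-one (C2 epimers)
Conditions: LiBH(s-Bu)3, THF, −78 °C; then H2O
Reagents that add atoms: none
Why: Conjugate hydride reduction of the enone by the hindered borohydride gives the saturated ketone, whose C2 configuration is irrelevant because it passes through an enamine in step 17.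

Step 17
Reactants: 24 dihydrocarvone
Product: 27 methyl 3-[(1R,4S)-1-methyl-2-oxo-4-(prop-1-en-2-yl)cyclohexyl]propanoate, via ketimine 25 (not isolated), via Michael adduct ketimine 26 (not isolated)
Conditions: (S)-PhCH(Me)NH2, TsOH (cat.), PhMe, reflux (−H2O); methyl acrylate, 40 °C; then 20% aq. AcOH
Reagents that add atoms: methyl acrylate, C=CC(=O)OC
Why: Asymmetric Michael addition of a chiral imine through its more substituted secondary enamine (aza-ene-type transfer anti to the phenyl group) should build the quaternary C10′ with the new chain trans to the isopropenyl group, the (S)-amine being the matched auxiliary for the R centre.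

Step 18
Reactants: 27 keto ester
Product: 28 3-[(1R,4S)-1-methyl-2-oxo-4-(prop-1-en-2-yl)cyclohexyl]propanoic acid
Conditions: LiOH, THF/H2O, 23 °C; then aq. HCl
Reagents that add atoms: lithium hydroxide, [Li+].[OH-]
Why: Saponification of the methyl ester frees the acid needed for decarboxylation without touching the non-epimerisable quaternary centre.

Step 19
Reactants: 28 keto acid
Product: 29 (2R,5S)-2-ethenyl-2-methyl-5-(prop-1-en-2-yl)cyclohexan-1-one
Conditions: Pb(OAc)4, Cu(OAc)2 (cat.), pyridine, PhH, 80 °C
Reagents that add atoms: none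
Why: Kochi oxidative decarboxylation turns the CH2CH2CO2H chain into the vinyl group through a primary alkyl radical that copper diacetate oxidises to the terminal alkene.

Step 20
Reactants: 29 vinyl ketone
Product: 30 2-ethenyl-2-methyl-5-(prop-1-en-2-yl)cyclohexane-1-carbonitrile (C2, C5 as in 29; C1 epimers)
Conditions: TosMIC, KOt-Bu, DME, EtOH, 0→40 °C
Reagents that add atoms: p-toluenesulfonylmethyl isocyanide, [C-]#[N+]CS(=O)(=O)c1ccc(C)cc1
Why: Van Leusen reductive cyanation converts the hindered ketone into the homologous nitrile in one operation and tolerates the alkenes.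

Step 21
Reactants: 30 nitrile
Product: 32 1-[(1S,2R,5S)-2-ethenyl-2-methyl-5-(prop-1-en-2-yl)cyclohexyl]ethan-1-one, via lithio ketimine 31 (not isolated)
Conditions: MeLi, Et2O, 0 °C; aq. HCl; then NaOMe, MeOH, 23 °C
Reagents that add atoms: methyllithium, [Li]C; water, O
Why: Addition of methyllithium to the nitrile and hydrolysis give the methyl ketone, and base equilibration should place the acetyl group equatorial, cis to the C7′ isopropenyl group and trans to the vinyl group.

Step 22
Reactants: 32 methyl ketone
Product: 33 1-[(1S,2R,5S)-2-ethenyl-5-(3-hydroxyprop-1-en-2-yl)-2-methylcyclohexyl]ethan-1-one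
Conditions: SeO2 (cat.), t-BuOOH, CH2Cl2, 23 °C
Reagents that add atoms: tert-butyl hydroperoxide, CC(C)(C)OO
Why: Selenium dioxide allylic hydroxylation (ene reaction, then [2,3]-shift) attacks the methyl group of the only isopropenyl unit present, since the vinyl group on the quaternary carbon has no allylic hydrogen.

Step 23
Reactants: 33 hydroxy ketone
Product: 34 2-[(1S,3R,4R)-4-ethenyl-4-methyl-3-(prop-1-en-2-yl)cyclohexyl]prop-2-en-1-ol
Conditions: Ph3PCH3Br, KOt-Bu (3 equiv), THF, 0→23 °C
Reagents that add atoms: methyltriphenylphosphonium bromide, C[P+](c1ccccc1)(c1ccccc1)c1ccccc1.[Br-]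
Why: Wittig methylenation of the methyl ketone creates the second isopropenyl group only after the first has been oxidised, so the two are never in competition.

Step 24
Reactants: 34 allylic alcohol
Product: 35 ent-β-elemenal, 2-[(1S,3R,4R)-4-ethenyl-4-methyl-3-(prop-1-en-2-yl)cyclohexyl]prop-2-enal
Conditions: MnO2, CH2Cl2, 23 °C
Reagents that add atoms: none
Why: Manganese dioxide oxidises the primary allylic alcohol selectively to the 2-substituted acrolein.

**Union**

Step 25
Reactants: 22 (+)-alantolactone; 35 ent-β-elemenal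
Product: 36 target spiro-dihydropyran
Conditions: PhMe (2 M), BHT (cat.), 140 °C, sealed tube
Reagents that add atoms: none
Why: Thermal hetero-Diels–Alder reaction of the 2-substituted acrolein as 1-oxadiene with the exocyclic methylene lactone should follow the regiochemistry of enal dimerisation (oxygen to C11, CH2 to C13) and take place on the convex face of the cis-fused lactone, syn to H7 and H8, which gives the spiro configuration of the target.

**Compound list**
1 | 4-(furan-2-yl)-4-oxobutanoic acid | O=C(O)CCC(=O)c1ccco1 | starting material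
2 | (R)-4-(furan-2-yl)-4-hydroxybutanoic acid | O=C(O)CC[C@@H](O)c1ccco1 | intermediate
3 | (R)-5-(furan-2-yl)oxolan-2-one | O=C1CC[C@H](c2ccco2)O1 | intermediate
4 | (R)-4-(furan-2-yl)-4-hydroxy-N-methoxy-N-methylbutanamide | CON(C)C(=O)CC[C@@H](O)c1ccco1 | intermediate
5 | (R)-4-[(tert-butyldimethylsilyl)oxy]-4-(furan-2-yl)-N-methoxy-N-methylbutanamide | CON(C)C(=O)CC[C@@H](O[Si](C)(C)C(C)(C)C)c1ccco1 | intermediate
6 | (R)-6-[(tert-butyldimethylsilyl)oxy]-6-(furan-2-yl)-2-methylhex-1-en-3-one | C=C(C)C(=O)CC[C@@H](O[Si](C)(C)C(C)(C)C)c1ccco1 | intermediate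
7 | cycloadduct, 4α-silyloxy-5α,8α-epoxy-10β-methyl-decal-6-en-1-one | C[C@]12C(=O)CC[C@@H](O[Si](C)(C)C(C)(C)C)[C@@]13O[C@H](C=C3)C2 | intermediate
8 | N-(tert-butyldimethylsilyl)hydrazone of 7 | C[C@]12C(=NN[Si](C)(C)C(C)(C)C)CC[C@@H](O[Si](C)(C)C(C)(C)C)[C@@]13O[C@H](C=C3)C2 | intermediate
9 | 4α-silyloxy-5α,8α-epoxy-10β-methyl-decal-6-ene | C[C@]12CCC[C@@H](O[Si](C)(C)C(C)(C)C)[C@@]13O[C@H](C=C3)C2 | intermediate
10 | 4α-hydroxy-5α,8α-epoxy-10β-methyl-decal-6-ene | C[C@]12CCC[C@@H](O)[C@@]13O[C@H](C=C3)C2 | intermediate
11 | 5α,8α-epoxy-10β-methyl-decal-6-en-4-one | C[C@]12CCCC(=O)[C@@]13O[C@H](C=C3)C2 | intermediate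
12 | 8α-hydroxy-10β-methyl-Δ6(7)-octal-4-one (C5 epimers) | O[C@@H]1C=CC2C(=O)CCC[C@]2(C)C1 | intermediate
13 | 8α-hydroxy-10β-methyl-Δ5(6)-octal-4-one | O[C@@H]1CC=C2C(=O)CCC[C@]2(C)C1 | intermediate
14 | 10β-methyl-Δ5(6)-octalin-4,8-dione | O=C1CC=C2C(=O)CCC[C@]2(C)C1 | intermediate
15 | methyl 2-(10β-methyl-4,8-dioxo-Δ5(6)-octalin-7-yl)acetate (C7 epimers) | COC(=O)CC1C=C2C(=O)CCC[C@]2(C)CC1=O | intermediate
16 | methyl 2-(8β-hydroxy-10β-methyl-4-oxo-Δ5(6)-octalin-7-yl)acetate (C7 epimers) | COC(=O)CC1C=C2C(=O)CCC[C@]2(C)C[C@H]1O | intermediate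
17 | 4-oxo-13,15-dinor-eudesm-5-en-12,8β-olide (7α-H, 8α-H) | C1C(=O)O[C@@H]2C[C@@]3(C)CCCC(=O)C3=C[C@@H]21 | intermediate
18 | 13-nor-eudesma-4(15),5-dien-12,8β-olide | C1C(=O)O[C@@H]2C[C@@]3(C)CCCC(=C)C3=C[C@@H]21 | intermediate
19 | 13-nor-11,13-dihydroalantolactone | C1C(=O)O[C@@H]2C[C@@]3(C)CCC[C@H](C)C3=C[C@@H]21 | intermediate
20 | 13-(dimethylamino)-11,13-dihydroalantolactone (C11 epimers) | CN(C)CC1C(=O)O[C@@H]2C[C@@]3(C)CCC[C@H](C)C3=C[C@@H]21 | intermediate
21 | trimethylammonium iodide of 20 | C[N+](C)(C)CC1C(=O)O[C@@H]2C[C@@]3(C)CCC[C@H](C)C3=C[C@@H]21.[I-] | intermediate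
22 | (+)-alantolactone | C=C1C(=O)O[C@@H]2C[C@@]3(C)CCC[C@H](C)C3=C[C@@H]21 | intermediate
23 | (S)-(+)-carvone | CC1=CC[C@H](C(C)=C)CC1=O | starting material
24 | (5S)-2-methyl-5-(prop-1-en-2-yl)cyclohexan-1-one (C2 epimers) | CC1CC[C@H](C(C)=C)CC1=O | intermediate
25 | N-[(S)-1-phenylethyl] ketimine of 24 | CC1CC[C@H](C(C)=C)CC1=N[C@@H](C)c1ccccc1 | intermediate
26 | N-[(S)-1-phenylethyl] ketimine of 27 | COC(=O)CC[C@@]1(C)CC[C@H](C(C)=C)CC1=N[C@@H](C)c1ccccc1 | intermediate
27 | methyl 3-[(1R,4S)-1-methyl-2-oxo-4-(prop-1-en-2-yl)cyclohexyl]propanoate | COC(=O)CC[C@@]1(C)CC[C@H](C(C)=C)CC1=O | intermediate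
28 | 3-[(1R,4S)-1-methyl-2-oxo-4-(prop-1-en-2-yl)cyclohexyl]propanoic acid | OC(=O)CC[C@@]1(C)CC[C@H](C(C)=C)CC1=O | intermediate
29 | (2R,5S)-2-ethenyl-2-methyl-5-(prop-1-en-2-yl)cyclohexan-1-one | C=C[C@@]1(C)CC[C@H](C(C)=C)CC1=O | intermediate
30 | 2-ethenyl-2-methyl-5-(prop-1-en-2-yl)cyclohexane-1-carbonitrile (C1 epimers) | C=C[C@@]1(C)CC[C@H](C(C)=C)CC1C#N | intermediate
31 | N-lithio methyl ketimine from 30 | C=C[C@@]1(C)CC[C@H](C(C)=C)CC1C(C)=N[Li] | intermediate
32 | 1-[(1S,2R,5S)-2-ethenyl-2-methyl-5-(prop-1-en-2-yl)cyclohexyl]ethan-1-one | C=C[C@@]1(C)CC[C@H](C(C)=C)C[C@@H]1C(C)=O | intermediate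
33 | 1-[(1S,2R,5S)-2-ethenyl-5-(3-hydroxyprop-1-en-2-yl)-2-methylcyclohexyl]ethan-1-one | C=C[C@@]1(C)CC[C@H](C(=C)CO)C[C@@H]1C(C)=O | intermediate
34 | 2-[(1S,3R,4R)-4-ethenyl-4-methyl-3-(prop-1-en-2-yl)cyclohexyl]prop-2-en-1-ol | C=C[C@@]1(C)CC[C@H](C(=C)CO)C[C@@H]1C(C)=C | intermediate
35 | ent-β-elemenal, 2-[(1S,3R,4R)-4-ethenyl-4-methyl-3-(prop-1-en-2-yl)cyclohexyl]prop-2-enal | C=C[C@@]1(C)CC[C@H](C(=C)C=O)C[C@@H]1C(C)=C | intermediate
36 | CNP0175206.1, spiro hetero-Diels–Alder adduct of 22 and 35 | C=C[C@@]1(C)CC[C@H](C2=CO[C@@]3(CC2)C(=O)O[C@@H]2C[C@@]4(C)CCC[C@H](C)C4=C[C@@H]23)C[C@@H]1C(=C)C | target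

**Step count and risks**
Total steps: 25 (15 for the eudesmanolide half, 9 for the elemane half, 1 union). Longest linear sequence: 16 (steps 1–15 and 25).

Steps most likely to fail:

Step 5. Ionisation of the furfuryl silyl ether by the Lewis acid, weak facial control by the C4 group, or cycloreversion on work-up may spoil the cycloaddition. The fallback gives up the oxygen relay and starts from 1. Thioketalisation (HS(CH2)3SH, BF3·OEt2) gives 4-[2-(furan-2-yl)-1,3-dithian-2-yl]butanoic acid F1, whose furfuryl carbon cannot ionise. The chemistry of steps 2 and 4 (amide coupling with MeNH(OMe)·HCl, then isopropenylmagnesium bromide) gives the dithiane Weinreb amide F2 and the dithiane enone F3. MeAlCl2 then gives the racemic dithiane cycloadduct F4, and the conditions of step 6 give the racemic 1-deoxo dithiane F5. MeI and CaCO3 in aqueous MeCN unmask racemic 11, and step 9 gives racemic 13. The enantiomers are separated there by lipase-catalysed acylation (Candida antarctica lipase B, vinyl acetate) as free alcohol and the acetate of 13 F6. The enantiomer needed, taken directly or after methanolysis of F6, comes back to the route at 13.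

Step 12. Hydride may attack the enone carbonyl or the β face of C8, or the C7 equilibration may stall or move the alkene out of the C5=C6 position. The fallback forms the C7–C11 bond intramolecularly and starts from 14. NaBH4 at −78 °C gives 8β-hydroxy-10β-methyl-Δ5(6)-octal-4-one F7 (hydride still anti to the C10 methyl group, no C7 centre yet). Bromoacetyl bromide and pyridine give the 8β-bromoacetate F8. Cs2CO3 in MeCN then closes the lactone by γ-alkylation of the extended enolate of the enone at C7. The five-membered tether can only give the cis-fused lactone, and the fallback comes back to the route at 17.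

Step 25. Thermal polymerisation or self-dimerisation of the enal, slow reaction of two hindered partners, or attack on the wrong face may defeat the cycloaddition. The fallback builds the dihydropyran stepwise from 35 and 22. Conjugate addition of PhSO2Na/AcOH to 35 and acetalisation (HC(OMe)3, PPTS) give the β-sulfonyl dimethyl acetal F9. Its α-sulfonyl carbanion (n-BuLi, THF, −78 °C) adds to C13 of 22, and the lactone enolate is trapped with (camphorsulfonyl)oxaziridine on the convex face to give the 11α-hydroxy sulfone acetal F10. Na(Hg) with Na2HPO4 in MeOH removes the sulfonyl group to give the hydroxy acetal F11. PPTS in refluxing PhH closes the cyclic acetal and eliminates methanol to the enol ether, and the fallback comes back to the route at 36.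

**Further compounds**
F1 | step 5 | 4-[2-(furan-2-yl)-1,3-dithian-2-yl]butanoic acid | OC(=O)CCC1(SCCCS1)c1ccco1
F2 | step 5 | 4-[2-(furan-2-yl)-1,3-dithian-2-yl]-N-methoxy-N-methylbutanamide | CON(C)C(=O)CCC1(SCCCS1)c1ccco1
F3 | step 5 | 6-[2-(furan-2-yl)-1,3-dithian-2-yl]-2-methylhex-1-en-3-one | C=C(C)C(=O)CCC1(SCCCS1)c1ccco1
F4 | step 5 | racemic dithiane cycloadduct (relative configuration as in 7, one enantiomer drawn) | C[C@]12C(=O)CCC3(SCCCS3)[C@@]14O[C@H](C=C4)C2
F5 | step 5 | racemic 1-deoxo dithiane cycloadduct (one enantiomer drawn) | C[C@]12CCCC3(SCCCS3)[C@@]14O[C@H](C=C4)C2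
F6 | step 5 | acetate of 13 | CC(=O)O[C@@H]1CC=C2C(=O)CCC[C@]2(C)C1
F7 | step 12 | 8β-hydroxy-10β-methyl-Δ5(6)-octal-4-one | O[C@H]1CC=C2C(=O)CCC[C@]2(C)C1
F8 | step 12 | 8β-(bromoacetoxy)-10β-methyl-Δ5(6)-octal-4-one | BrCC(=O)O[C@H]1CC=C2C(=O)CCC[C@]2(C)C1
F9 | step 25 | β-(phenylsulfonyl) dimethyl acetal from 35 (new CH centre as epimers) | C=C[C@@]1(C)CC[C@H](C(CS(=O)(=O)c2ccccc2)C(OC)OC)C[C@@H]1C(=C)C
F10 | step 25 | 11α-hydroxy sulfone acetal (Michael adduct of F9 and 22, side-chain centres as epimers) | C=C[C@@]1(C)CC[C@H](C(C(OC)OC)C(C[C@]2(O)C(=O)O[C@@H]3C[C@@]4(C)CCC[C@H](C)C4=C[C@@H]32)S(=O)(=O)c2ccccc2)C[C@@H]1C(=C)C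
F11 | step 25 | 11α-hydroxy acetal after desulfonylation | C=C[C@@]1(C)CC[C@H](C(CC[C@]2(O)C(=O)O[C@@H]3C[C@@]4(C)CCC[C@H](C)C4=C[C@@H]32)C(OC)OC)C[C@@H]1C(=C)C
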